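We come back at the end to a neighbour of the flask dawn, charged with more protonated nucleophile; first the three flasks as they stand.

    electrophile + nucleophile → acid set free + target (k1 = 9400 /M/s)
    acid set free + free base ⇌ salt of the base, settled at all times (K2 = 7.3 × 10⁵ /M)
    solid electrophile ⇌ electrophile, rate k3*(cs3 - [electrophile]) while solid is left; crystals form when [electrophile] > cs3 (cs3 = 0.49 mM, k3 = 0.266 /s)
    nucleophile + acid set free ⇌ protonated nucleophile, settled at all times (K4 = 5.9 × 10⁶ /M)

common to all: solid electrophile 0.0010 M; protonated nucleophile 0.950 mM; time 3.0 s

|  | free base | remark |
|---|---|---|
| noon | 0.500 mM (fed, over 1.5 s) | the fed solution adds 0.10 times the starting volume |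
| dusk | 1.00 mM (fed, over 1.5 s) | the fed solution adds 0.10 times the starting volume |
| dawn | 2.00 mM (fed, over 1.5 s) | the fed solution adds 0.10 times the starting volume |

- charges are per starting volume, the dose included; the dosed solution carries all of it
- as a solid, counted per litre of solution: solid electrophile
- at the start none of the solid electrophile is in solution
- what has only dissolved of solid electrophile counts as not reacted
- run time (noon): 3.0 s

1. part of the solid electrophile that has reacted (what has only dissolved counts as not reacted) at the end, noon
2. part of the solid electrophile that has reacted (what has only dissolved counts as not reacted) at the end, dusk
3. part of the solid electrophile that has reacted (what has only dissolved counts as not reacted) at the end, dawn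
4. what raising the concentration of free base from its lowest to its highest value here does to the part of the solid electrophile that has reacted (what has only dissolved counts as not reacted) (changes below 5 percentage points count as none) (it falls / it rises / no change)

The bench rule says that what dissolves reacts. The solid gives at most s = k3·cs3 = 0.130 mM/s, so over the run the rule allows 39.1 % of the charge in each of the flasks. We leave the dilution by the feed aside.

To find where the rule stops working, we follow one dissolved molecule of electrophile. It stands in solution until it meets a free nucleophile, and free nucleophile exists as far as the free base takes protons from the protonated nucleophile, with exchange constant K2/K4 = 0.124. We take half the base charge as on hand and set the nucleophile equal to the salt of the base, so that the free nucleophile N is the square root of that constant times the charge of protonated nucleophile times that half of the base. With N held steady, the electrophile goes by a pseudo-first-order path, and 1/(k1·N) is 0.621 s in noon, 0.439 s in dusk and 0.310 s in dawn. We call this the wait: the mean time a dissolved molecule stands before a nucleophile takes it.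

The rule holds while the wait and the feed are small against the run, but the ratio tf/t1 is 0.500. So we start the clock halfway through the feed and take off the wait, which gives s·(t1 − tf/2 − wait): 21.2 % in noon, 23.6 % in dusk and 25.3 % in dawn. That is a rise of 4 percentage points, under the 5 points that counts as a change.

The forecast gives 16.5 %, 24 % and 30 %, and for the trend it differs from us: it rises. Its ground: “In the lower-base charges it becomes nucleophile-limited as the base is used up”.

The flasks give 17.2 %, 23.4 % and 28.4 %; it rises, by 11 points. From the nucleophile standing at the end, the wait is 3.67 s in noon and 0.930 s in dawn, longer in noon and in each flask longer than the wait we reckoned. At the end, electrophile stands at 16.9 % in noon against 8.87 % in dawn. With the other amounts and the time held, the dusk answer moves by 5 points at 8.23 × 10⁻⁴ M or 0.00127 M of solid electrophile, or at 0.569 mM or 1.99 mM of free base. With 0.0038 M of protonated nucleophile, the neighbour's reckoned wait is 0.155 s, shorter than dawn's reckoned wait by a factor 2.00; at the end dawn's electrophile stands 2.15 times the neighbour's 4.13 %, and the neighbour's target reaches 35.3 %.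

The constants used here are invented; the flask was simulated.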